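## Analysis of the target

The target is a fully substituted 1,4-benzoquinone. In ubiquinone numbering the ring carries C1=O, C2–OCH3, C3–OH, C4=O, C5–CH3 and C6–C1′H2 of an all-E hexaprenyl chain (C1′–C24′). There is no stereogenic centre. The stereochemical content is five E-trisubstituted alkenes (C2′, C6′, C10′, C14′, C18′) of the same head-to-tail type plus a terminal isopropylidene, and each must be kept through every step.

The hydroxyquinone is a redox-active, metal-chelating vinylogous acid that is attacked by nucleophiles and strong base. The skipped polyene cyclises or isomerises under protic or Lewis acid, and C1′H2 is doubly activated.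

The real difficulty is regiochemical. C2–OCH3 and C3–OH differ only in their remote neighbours (chain at C6, methyl at C5), so no reagent can tell them apart once both sit on the ring.

The feature that invites an annulation is this: C1, C2, C3 and C4 with their four oxygens are the skeleton of squaric acid monomethyl ester (used as its lithium salt 16) with the C1–C4 bond opened, and C5(CH3)=C6 is a but-2-en-2-yl unit. The monoanion of that ester is symmetric. Its only ketone carbon (future C4) lies across the four-membered ring from C–OCH3 (future C2), and the two oxido carbons (future C1 and C3) are equivalent. Bonding C5 to that ketone therefore places the hydroxyl at C3, on the methyl side, without asking any reagent for selectivity.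

## Retrosynthetic reasoning

**22 to 19 (ring bond C1–C6; four-ring bond C1–C4 restored).** Target 22 is the oxidised, desilylated form of arene 21. Arene 21 is the tautomer of the 6π-electrocyclisation product of dienylketene 20, and 20 is the ring-opened form of cyclobutenone 19. Cutting C1–C6 and re-closing C1–C4 reduces the hexasubstituted six-membered ring to a four-membered ring that already carries all six substituents in the right order. The forward reaction is a purely thermal ring expansion followed by a mild oxidation.

**19 to 17 and 16 (bond C4–C5).** This cut separates the oxygenated C4 unit from the carbon unit C5(CH3)=C6–chain. The bond is cut here because the C4 partner, salt 16, has only one ketone, so the alkenyl nucleophile 17 can only arrive at the future C4. A neutral mixed dialkyl squarate would offer two nearly equal carbonyls. The forward step has to achieve a carbonyl addition to an anionic substrate and a double O-silylation.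

**17 to 14, then 14 to 10 and 13 (bond C6–C1′).** The alkenyllithium 17 comes from alkenyl bromide 14 by halogen–lithium exchange. Bromide 14 is cut between its C3 (future C6) and C4 (future C1′) into the allylic bromide 10 and the bromo-alkenylboronate 13. The ring-to-chain bond is thus made on an acyclic alkene before any ring exists, which avoids aromatic substitution and directing groups. The coupling must keep the 2′E geometry and leave the alkenyl bromide untouched.

**13 to 11.** The boronate is the syn-bromoboration product of propyne 11. Propyne supplies C5, the C5 methyl group and C6 of the quinone with defined positions of bromine and boron.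

**10 to 9, 7, then 5 and 3; 3 to 2 to 1; 5 to 4.** Bromide 10 comes from hexaprenol 9. Its chain is cut in the middle (C12–C13 of 7) into two farnesyl units: sulfone 5 (from bromide 4) as the nucleophile and ω-bromo acetate 3 (from acetate 1 through allylic alcohol 2) as the electrophile. The sulfone fixes the site of C–C bond formation, so all five E-alkenes are inherited from the two farnesyl units and none has to be made.

**16 to 15.** Salt 16 is the mono-saponification product of dimethyl squarate 15.

## Alternatives that were turned down

**Alternative 1:** The textbook cut is C6–C1′, made last on a ready aromatic ring. Aryl bromide A1 has C1–O and C4–O masked as methyl ethers and O3 as a methoxymethyl ether. It would be lithiated, transmetalated to copper and allylated with 10 to give A2. Oxidative demethylation of the para pair and acetal cleavage would then give 22.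
- The key step forms one sp2–sp3 bond and solves nothing of the regiochemical problem.
- The O2/O3 distinction must be written into A1 by about six linear arene steps (formylation, chelation-controlled demethylation, aryl formate oxidation, two protections, bromination).
- The final oxidant must pick the right para pair among four oxygens, and the acetal must be cleaved by acid beside six trisubstituted alkenes.
- It is the route most chemists would draw first.

**Alternative 2:** C6–C1′ by a like-polarity radical union on the finished quinone. Decarboxylation of acid A4, by a one-electron oxidant or at the anode, would give the hexaprenyl radical, which would add to the free C6–H of fumigatin A3.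
- The allylic radical is ambident, and attack through C3′ gives the tert-alkyl isomer.
- Rotation within the radical erodes the 2′E geometry.
- The oxidant or anode that triggers decarboxylation also attacks the electron-rich trisubstituted alkenes and the hydroxyquinone.
- A3 needs about four arene steps and A4 a one-carbon homologation of 10, so nothing is saved.

**Alternative 3:** The biosynthetic order, with C3–O formed last. 5-Demethoxyubiquinone-6 A5 would be epoxidised at C2=C3 with a nucleophilic peroxide to A6, and base would open the epoxide to the hydroxyquinone.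
- C3 of A5 is the β-carbon of a methoxy enol ether, the least electrophilic alkene carbon of the quinone.
- The dialkyl C5=C6 bond is the normal site of such epoxidations, and nothing in the substrate steers the peroxide.
- A5 still needs its own ring synthesis or chain coupling, and two redox steps follow it.
- The regiochemical question is only traded for a site-selectivity question.

Key step: step 11

Assumption: compounds 1, 4, 11 and 15 are taken as commercial single isomers; all-E hexaprenol is not treated as commercial, so the chain is built from two farnesyl units.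

Assumption: the target is made as the 3-hydroxy-1,4-quinone tautomer given in the SMILES; its ortho-quinone tautomer is not a separate compound.

## Route

Step 1
Reactants: 1 (2E,6E)-farnesyl acetate
Product: 2 (2E,6E,10E)-12-hydroxy-3,7,11-trimethyldodeca-2,6,10-trien-1-yl acetate
Conditions: SeO2 (0.3 equiv), t-BuOOH (70% aq., 3 equiv), salicylic acid (0.1 equiv), CH2Cl2, 0 °C → rt
Reagents that add atoms: tert-butyl hydroperoxide, CC(C)(C)OO (terminal oxygen source); selenium dioxide, O=[Se]=O (oxygen-transfer catalyst)
Why: Riley allylic oxidation (ene reaction, then [2,3]-sigmatropic shift) should take place at the terminal, most electron-rich trisubstituted alkene and at its E-methyl group, which sets the 10E geometry. The C2 alkene is deactivated by the allylic acetate.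

Step 2
Reactants: 2 (2E,6E,10E)-12-hydroxy-3,7,11-trimethyldodeca-2,6,10-trien-1-yl acetate
Product: 3 (2E,6E,10E)-12-bromo-3,7,11-trimethyldodeca-2,6,10-trien-1-yl acetate
Conditions: CBr4, PPh3, CH2Cl2, 0 °C
Reagents that add atoms: carbon tetrabromide, BrC(Br)(Br)Br
Why: Appel bromination of a primary allylic alcohol is neutral and proceeds by SN2 displacement on the oxyphosphonium ion, so neither allylic transposition nor E/Z change is expected. The acetate is inert.

Step 3
Reactants: 4 (2E,6E)-farnesyl bromide
Product: 5 {[(2E,6E)-3,7,11-trimethyldodeca-2,6,10-trien-1-yl]sulfonyl}benzene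
Conditions: PhSO2Na, DMF, rt
Reagents that add atoms: sodium benzenesulfinate, [Na+].[O-]S(=O)c1ccccc1
Why: SN2 S-alkylation of the sulfinate at the primary allylic carbon should give the allylic sulfone with the 2E geometry unchanged.

Step 4
Reactants: 5 {[(2E,6E)-3,7,11-trimethyldodeca-2,6,10-trien-1-yl]sulfonyl}benzene; 3 (2E,6E,10E)-12-bromo-3,7,11-trimethyldodeca-2,6,10-trien-1-yl acetate
Product: 7 (2E,6E,10E,14E,18E)-3,7,11,15,19,23-hexamethyl-13-(phenylsulfonyl)tetracosa-2,6,10,14,18,22-hexaen-1-yl acetate (racemic at C13), via lithiated sulfone 6 (not isolated)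
Conditions: n-BuLi (1.0 equiv), THF/DMPU, −78 °C; then 3, −78 → −30 °C
Reagents that add atoms: none
Why: Biellmann-type alkylation: the sulfonyl group makes the allyl anion react at its α-carbon, so the two farnesyl units join head to tail with all E-alkenes retained. The anion is preformed with one equivalent of base so that no free alkyllithium meets the acetate. The new stereocentre at C13 forms as a racemate and is removed in step 5.

Step 5
Reactants: 7 (2E,6E,10E,14E,18E)-3,7,11,15,19,23-hexamethyl-13-(phenylsulfonyl)tetracosa-2,6,10,14,18,22-hexaen-1-yl acetate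
Product: 9 (2E,6E,10E,14E,18E)-3,7,11,15,19,23-hexamethyltetracosa-2,6,10,14,18,22-hexaen-1-ol, via sulfonyl alkoxide 8 (not isolated)
Conditions: LiBHEt3 (4 equiv), THF, −78 → 0 °C; then PdCl2(dppp) (5 mol %), 0 °C → rt
Reagents that add atoms: none
Why: The hydride first cleaves the acetate to the alkoxide, which cannot ionise. Palladium-catalysed allylic substitution of sulfinate by hydride then delivers hydrogen to the less substituted terminus of the π-allyl intermediate (the carbon that bore sulfur), so the C14 alkene should stay in place and E.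

Step 6
Reactants: 9 (2E,6E,10E,14E,18E)-3,7,11,15,19,23-hexamethyltetracosa-2,6,10,14,18,22-hexaen-1-ol
Product: 10 (2E,6E,10E,14E,18E)-1-bromo-3,7,11,15,19,23-hexamethyltetracosa-2,6,10,14,18,22-hexaene
Conditions: PBr3 (0.4 equiv), Et2O, −10 °C; used crude at once
Reagents that add atoms: phosphorus tribromide, BrP(Br)Br
Why: Bromination of a primary prenyl-type alcohol through its phosphite proceeds by SN2 at low temperature, as for farnesyl bromide, without allylic shift or loss of the 2E geometry.

Step 7
Reactants: 11 propyne
Product: 13 2-[(1Z)-2-bromoprop-1-en-1-yl]-4,4,5,5-tetramethyl-1,3,2-dioxaborolane, via dibromoborane 12 (not isolated)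
Conditions: BBr3, CH2Cl2, −78 °C → rt; then pinacol, −78 °C → rt
Reagents that add atoms: boron tribromide, BrB(Br)Br; pinacol, CC(C)(O)C(C)(C)O
Why: Syn-bromoboration of the terminal alkyne puts bromine on the internal and boron on the terminal carbon, cis to each other. Esterification with pinacol fixes this Z geometry.

Step 8
Reactants: 10 (2E,6E,10E,14E,18E)-1-bromo-3,7,11,15,19,23-hexamethyltetracosa-2,6,10,14,18,22-hexaene (1.15 equiv); 13 2-[(1Z)-2-bromoprop-1-en-1-yl]-4,4,5,5-tetramethyl-1,3,2-dioxaborolane
Product: 14 (2Z,5E,9E,13E,17E,21E)-2-bromo-6,10,14,18,22,26-hexamethylheptacosa-2,5,9,13,17,21,25-heptaene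
Conditions: Pd(PPh3)4 (5 mol %), K3PO4 (3 M aq.), THF, 40 °C
Reagents that add atoms: none
Why: Suzuki–Miyaura allyl–alkenyl coupling: zerovalent palladium adds to the allylic C–Br bond far faster than to an alkenyl C–Br bond, and 10 is kept in slight excess so the alkenyl bromide is never the only electrophile. Coupling should occur at the primary allyl terminus with the 5E (former 2′E) geometry retained, and the alkenylboron geometry is transferred with retention.

Step 9
Reactants: 15 dimethyl squarate (3,4-dimethoxycyclobut-3-ene-1,2-dione)
Product: 16 lithium 2-methoxy-3,4-dioxocyclobut-1-en-1-olate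
Conditions: LiOH·H2O (1.0 equiv), MeOH/H2O, 0 °C → rt; evaporation; azeotropic drying (toluene), 60 °C, high vacuum
Reagents that add atoms: lithium hydroxide, [Li+].[OH-]
Why: Hydroxide adds to the vinylogous ester carbon and expels methoxide (addition–elimination). The monoanion formed resists a second attack, so the mono-salt should result. Rigorous drying is needed because step 10 uses an organolithium.

Step 10
Reactants: 14 (2Z,5E,9E,13E,17E,21E)-2-bromo-6,10,14,18,22,26-hexamethylheptacosa-2,5,9,13,17,21,25-heptaene; 16 lithium 2-methoxy-3,4-dioxocyclobut-1-en-1-olate (1.3 equiv)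
Product: 19 4-[(2Z,5E,9E,13E,17E,21E)-6,10,14,18,22,26-hexamethylheptacosa-2,5,9,13,17,21,25-heptaen-2-yl]-2-methoxy-3,4-bis(trimethylsilyloxy)cyclobut-2-en-1-one (racemic; crude), via alkenyllithium 17 (not isolated), via dilithium adduct 18 (not isolated)
Conditions: t-BuLi (2.05 equiv), Et2O, −78 °C; then 16, THF/DMPU, −78 → −30 °C; then Me3SiCl (4 equiv), −78 → 0 °C; pentane, filtration under argon
Reagents that add atoms: chlorotrimethylsilane, C[Si](C)(C)Cl
Why: Proposed new method: 1,2-addition of an organolithium to a squarate monoester salt is not described; in 16 the charge is shared by the two equivalent oxido carbons, which are thereby switched off as electrophiles, and the carbonyl opposite C–OCH3 is the only ketone left, so 17 (formed from 14 by bromine–lithium exchange with retention of geometry) can add at one position only and silylation of either enantiotopic enolate oxygen of 18 gives the same constitution. The closest known reaction type is the 1,2-addition of alkenyllithiums to dialkyl squarates at −78 °C with O-silylation of the adduct, the neutral case in which the two carbonyls are not distinguished. The new stereocentre of 19 forms as a racemate and is erased in step 11.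

Step 11
Reactants: 19 4-[(2Z,5E,9E,13E,17E,21E)-6,10,14,18,22,26-hexamethylheptacosa-2,5,9,13,17,21,25-heptaen-2-yl]-2-methoxy-3,4-bis(trimethylsilyloxy)cyclobut-2-en-1-one
Product: 22 3-hydroxy-2-methoxy-5-methyl-6-[(2E,6E,10E,14E,18E)-3,7,11,15,19,23-hexamethyltetracosa-2,6,10,14,18,22-hexaen-1-yl]cyclohexa-2,5-diene-1,4-dione (3-demethylubiquinone-6), via dienylketene 20 (not isolated), via silylated hydroquinone 21 (not isolated)
Conditions: toluene (degassed), 110 °C; then FeCl3·6H2O (2.5 equiv), i-PrOH/H2O, 0 °C → rt
Reagents that add atoms: none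
Why: Moore ring expansion: heating opens the four-membered ring by a conrotatory 4π electrocyclic reaction at the bond between the carbonyl carbon and the silyloxy-bearing sp3 carbon, and because the donor silyloxy group rotates outward the alkenyl group turns inward, so dienylketene 20 has its ketene carbon next to the alkene terminus. A thermal 6π electrocyclisation of 20 (disrotatory, six-membered ring closure through the quinone C1–C6 bond) gives a cyclohexadienone that aromatises by tautomerisation of the C6–H to arene 21. The closest known reaction type is the thermal rearrangement of 4-alkenyl-4-silyloxy-2,3-dialkoxycyclobutenones to tetraoxygenated hydroquinone monosilyl ethers in boiling toluene or xylene. No stereocentre is formed: the racemic centre of 19 is destroyed, the geometry of the alkenyl double bond is irrelevant because its terminus becomes aromatic C6, and the chain alkenes are spectators under neutral thermal conditions. The selectivity needed is regiochemical and is already fixed in 19: only one C(sp3)–C(=O) bond can open, so C5 with its methyl ends beside the carbonyl flanked by the silyloxy carbon (C3) and C6 beside the carbonyl flanked by C–OCH3 (C2). FeCl3 in aqueous alcohol hydrolyses the two silyl ethers and oxidises the trihydroxyarene to the hydroxyquinone by two one-electron steps, and trivalent iron does not attack isolated trisubstituted alkenes.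

## Compound list

1 | (2E,6E)-farnesyl acetate [(2E,6E)-3,7,11-trimethyldodeca-2,6,10-trien-1-yl acetate] | CC(=O)OC/C=C(\C)CC/C=C(\C)CCC=C(C)C | starting material
2 | (2E,6E,10E)-12-hydroxy-3,7,11-trimethyldodeca-2,6,10-trien-1-yl acetate | CC(=O)OC/C=C(\C)CC/C=C(\C)CC/C=C(\C)CO | intermediate
3 | (2E,6E,10E)-12-bromo-3,7,11-trimethyldodeca-2,6,10-trien-1-yl acetate | CC(=O)OC/C=C(\C)CC/C=C(\C)CC/C=C(\C)CBr | intermediate
4 | (2E,6E)-farnesyl bromide [(2E,6E)-1-bromo-3,7,11-trimethyldodeca-2,6,10-triene] | BrC/C=C(\C)CC/C=C(\C)CCC=C(C)C | starting material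
5 | {[(2E,6E)-3,7,11-trimethyldodeca-2,6,10-trien-1-yl]sulfonyl}benzene | O=S(=O)(C/C=C(\C)CC/C=C(\C)CCC=C(C)C)c1ccccc1 | intermediate
6 | lithium (2E,6E)-3,7,11-trimethyl-1-(phenylsulfonyl)dodeca-2,6,10-trien-1-ide (lithiated sulfone) | [Li]C(/C=C(\C)CC/C=C(\C)CCC=C(C)C)S(=O)(=O)c1ccccc1 | intermediate
7 | (2E,6E,10E,14E,18E)-3,7,11,15,19,23-hexamethyl-13-(phenylsulfonyl)tetracosa-2,6,10,14,18,22-hexaen-1-yl acetate (racemic at C13) | CC(=O)OC/C=C(\C)CC/C=C(\C)CC/C=C(\C)CC(/C=C(\C)CC/C=C(\C)CCC=C(C)C)S(=O)(=O)c1ccccc1 | intermediate
8 | lithium (2E,6E,10E,14E,18E)-3,7,11,15,19,23-hexamethyl-13-(phenylsulfonyl)tetracosa-2,6,10,14,18,22-hexaen-1-olate (racemic at C13) | [Li+].[O-]C/C=C(\C)CC/C=C(\C)CC/C=C(\C)CC(/C=C(\C)CC/C=C(\C)CCC=C(C)C)S(=O)(=O)c1ccccc1 | intermediate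
9 | (2E,6E,10E,14E,18E)-3,7,11,15,19,23-hexamethyltetracosa-2,6,10,14,18,22-hexaen-1-ol (all-E hexaprenol) | OC/C=C(\C)CC/C=C(\C)CC/C=C(\C)CC/C=C(\C)CC/C=C(\C)CCC=C(C)C | intermediate
10 | (2E,6E,10E,14E,18E)-1-bromo-3,7,11,15,19,23-hexamethyltetracosa-2,6,10,14,18,22-hexaene (hexaprenyl bromide) | BrC/C=C(\C)CC/C=C(\C)CC/C=C(\C)CC/C=C(\C)CC/C=C(\C)CCC=C(C)C | intermediate
11 | propyne | CC#C | starting material
12 | dibromo[(1Z)-2-bromoprop-1-en-1-yl]borane | C/C(Br)=C/B(Br)Br | intermediate
13 | 2-[(1Z)-2-bromoprop-1-en-1-yl]-4,4,5,5-tetramethyl-1,3,2-dioxaborolane | C/C(Br)=C/B1OC(C)(C)C(C)(C)O1 | intermediate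
14 | (2Z,5E,9E,13E,17E,21E)-2-bromo-6,10,14,18,22,26-hexamethylheptacosa-2,5,9,13,17,21,25-heptaene | C/C(Br)=C/C/C=C(\C)CC/C=C(\C)CC/C=C(\C)CC/C=C(\C)CC/C=C(\C)CCC=C(C)C | intermediate
15 | dimethyl squarate (3,4-dimethoxycyclobut-3-ene-1,2-dione) | COC1=C(OC)C(=O)C1=O | starting material
16 | lithium 2-methoxy-3,4-dioxocyclobut-1-en-1-olate | [Li+].COC1=C([O-])C(=O)C1=O | intermediate
17 | [(2E,5E,9E,13E,17E,21E)-6,10,14,18,22,26-hexamethylheptacosa-2,5,9,13,17,21,25-heptaen-2-yl]lithium (same geometry as 14; the C2 descriptor changes because lithium ranks below methyl) | C/C([Li])=C/C/C=C(\C)CC/C=C(\C)CC/C=C(\C)CC/C=C(\C)CC/C=C(\C)CCC=C(C)C | intermediate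
18 | dilithium 4-[(2Z,5E,9E,13E,17E,21E)-6,10,14,18,22,26-hexamethylheptacosa-2,5,9,13,17,21,25-heptaen-2-yl]-2-methoxy-3-oxocyclobut-1-ene-1,4-bis(olate) | [Li+].[Li+].COC1=C([O-])C([O-])(/C(C)=C\C/C=C(\C)CC/C=C(\C)CC/C=C(\C)CC/C=C(\C)CC/C=C(\C)CCC=C(C)C)C1=O | intermediate
19 | 4-[(2Z,5E,9E,13E,17E,21E)-6,10,14,18,22,26-hexamethylheptacosa-2,5,9,13,17,21,25-heptaen-2-yl]-2-methoxy-3,4-bis(trimethylsilyloxy)cyclobut-2-en-1-one (racemic) | COC1=C(O[Si](C)(C)C)C(O[Si](C)(C)C)(/C(C)=C\C/C=C(\C)CC/C=C(\C)CC/C=C(\C)CC/C=C(\C)CC/C=C(\C)CCC=C(C)C)C1=O | intermediate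
20 | (3Z,5Z,8E,12E,16E,20E,24E)-2-methoxy-5,9,13,17,21,25,29-heptamethyl-3,4-bis(trimethylsilyloxy)triaconta-1,3,5,8,12,16,20,24,28-nonaen-1-one (dienylketene) | O=C=C(OC)/C(O[Si](C)(C)C)=C(O[Si](C)(C)C)\C(C)=C/C/C=C(\C)CC/C=C(\C)CC/C=C(\C)CC/C=C(\C)CC/C=C(\C)CCC=C(C)C | intermediate
21 | 6-[(2E,6E,10E,14E,18E)-3,7,11,15,19,23-hexamethyltetracosa-2,6,10,14,18,22-hexaen-1-yl]-2-methoxy-5-methyl-3,4-bis(trimethylsilyloxy)phenol | COc1c(O)c(C/C=C(\C)CC/C=C(\C)CC/C=C(\C)CC/C=C(\C)CC/C=C(\C)CCC=C(C)C)c(C)c(O[Si](C)(C)C)c1O[Si](C)(C)C | intermediate
22 | 3-hydroxy-2-methoxy-5-methyl-6-[(2E,6E,10E,14E,18E)-3,7,11,15,19,23-hexamethyltetracosa-2,6,10,14,18,22-hexaen-1-yl]cyclohexa-2,5-diene-1,4-dione (3-demethylubiquinone-6) | COC1=C(O)C(=O)C(C)=C(C/C=C(\C)CC/C=C(\C)CC/C=C(\C)CC/C=C(\C)CC/C=C(\C)CCC=C(C)C)C1=O | target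

## Step count and least certain steps

Total step count: 11. Longest linear sequence: 8 steps (1, 2, 4, 5, 6, 8, 10, 11).

**Step 10 (proposed new method).** Carbonyl addition may be slow or fail because salt 16 is poorly soluble and its ketone is deactivated by the negative charge. On warming, 17 would then be consumed by proton transfer, either from water or methanol retained by the salt or from the bis-allylic CH2 of a second molecule. Attack at an oxido carbon is a second possible diversion.

The fallback sets out from 14 (converted into 17 as in step 10) and neutral 15. The classical 1,2-addition of the alkenyllithium to the diester at −78 °C should give 4-hydroxy-2,3-dimethoxy-4-alkenylcyclobutenone F1. Its methoxy group at the vinylogous ester position, the ring carbon next to the carbinol, is then replaced by oxide through addition–elimination with LiOH in aqueous THF at 0 °C, the same reaction type as step 9. This gives lithium enolate F2, which is dried and bis-silylated (Me3SiCl, Et3N) and rejoins the route at 19. The two methoxy groups are told apart by the same vinylogy principle, but after the C–C bond has been made.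

**Step 11 (key step).** The labile silyl enol ether or carbinol silyl ether may be lost before the ring opens. Acid-promoted ionisation of the tertiary bis-allylic carbinol (allylic transposition with loss of methanol) or trapping of the ketene by adventitious water would then compete with the electrocyclisation. At the end, iron chelation or over-oxidation of the electron-rich hydroxyquinone can lower recovery.

The fallback abandons the annulation and sets out from hexaprenol 9. Purchased 2,3,4-trimethoxy-6-methylbenzaldehyde F3 is demethylated at the methoxy group ortho to the formyl group with BCl3 (chelation control) to 2-hydroxy-3,4-dimethoxy-6-methylbenzaldehyde F4. Dakin oxidation (H2O2, NaOH) gives 3,4-dimethoxy-6-methylbenzene-1,2-diol F5. Friedel–Crafts alkylation of F5 with 9 (BF3·OEt2, dioxane) at its only free ring position gives the hexaprenylated catechol F6. Oxidation with FeCl3 in aqueous i-PrOH to the ortho-quinone, hydrolysis of its vinylogous ester methoxy group (the one para to a hydroxyl) in the same medium and tautomerisation lead back to the route at 22.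

**Step 8.** Zerovalent palladium may insert into the alkenyl C–Br bond of 13 or 14 once the allylic bromide runs low, leading to oligomerisation. The π-allyl intermediate may lose the 2′E geometry or couple at the branched terminus, and the aqueous base may hydrolyse 10.

The fallback sets out from 11 and 10. Palladium-catalysed syn-distannation of 11 with Me3SnSnMe3 (Pd(PPh3)4) gives (Z)-1,2-bis(trimethylstannyl)prop-1-ene F7. Stille coupling of 10 at the less hindered terminal tin (Pd2(dba)3, AsPh3, THF) gives alkenylstannane F8, which carries no carbon–halogen bond during the palladium step. Tin–lithium exchange with MeLi (THF, −78 → 0 °C) then releases the alkenyllithium with retention, and the route is rejoined at 17.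

## Further compounds

F1 | step 10 | 4-hydroxy-2,3-dimethoxy-4-[(2Z,5E,9E,13E,17E,21E)-6,10,14,18,22,26-hexamethylheptacosa-2,5,9,13,17,21,25-heptaen-2-yl]cyclobut-2-en-1-one (racemic) | COC1=C(OC)C(O)(/C(C)=C\C/C=C(\C)CC/C=C(\C)CC/C=C(\C)CC/C=C(\C)CC/C=C(\C)CCC=C(C)C)C1=O
F2 | step 10 | lithium 4-hydroxy-2-methoxy-3-oxo-4-[(2Z,5E,9E,13E,17E,21E)-6,10,14,18,22,26-hexamethylheptacosa-2,5,9,13,17,21,25-heptaen-2-yl]cyclobut-1-en-1-olate (racemic) | [Li+].COC1=C([O-])C(O)(/C(C)=C\C/C=C(\C)CC/C=C(\C)CC/C=C(\C)CC/C=C(\C)CC/C=C(\C)CCC=C(C)C)C1=O
F3 | step 11 | 2,3,4-trimethoxy-6-methylbenzaldehyde (purchased) | COc1cc(C)c(C=O)c(OC)c1OC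
F4 | step 11 | 2-hydroxy-3,4-dimethoxy-6-methylbenzaldehyde | COc1cc(C)c(C=O)c(O)c1OC
F5 | step 11 | 3,4-dimethoxy-6-methylbenzene-1,2-diol | COc1cc(C)c(O)c(O)c1OC
F6 | step 11 | 3,4-dimethoxy-6-methyl-5-[(2E,6E,10E,14E,18E)-3,7,11,15,19,23-hexamethyltetracosa-2,6,10,14,18,22-hexaen-1-yl]benzene-1,2-diol | COc1c(C/C=C(\C)CC/C=C(\C)CC/C=C(\C)CC/C=C(\C)CC/C=C(\C)CCC=C(C)C)c(C)c(O)c(O)c1OC
F7 | step 8 | (Z)-1,2-bis(trimethylstannyl)prop-1-ene | C/C([Sn](C)(C)C)=C/[Sn](C)(C)C
F8 | step 8 | trimethyl[(2Z,5E,9E,13E,17E,21E)-6,10,14,18,22,26-hexamethylheptacosa-2,5,9,13,17,21,25-heptaen-2-yl]stannane | C/C([Sn](C)(C)C)=C/C/C=C(\C)CC/C=C(\C)CC/C=C(\C)CC/C=C(\C)CC/C=C(\C)CCC=C(C)C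
A1 | alternative 1 | 1-bromo-2,3,5-trimethoxy-4-(methoxymethoxy)-6-methylbenzene | COCOc1c(OC)c(OC)c(Br)c(C)c1OC
A2 | alternative 1 | 1,2,4-trimethoxy-3-(methoxymethoxy)-5-methyl-6-[(2E,6E,10E,14E,18E)-3,7,11,15,19,23-hexamethyltetracosa-2,6,10,14,18,22-hexaen-1-yl]benzene | COCOc1c(OC)c(OC)c(C/C=C(\C)CC/C=C(\C)CC/C=C(\C)CC/C=C(\C)CC/C=C(\C)CCC=C(C)C)c(C)c1OC
A3 | alternative 2 | fumigatin (3-hydroxy-2-methoxy-5-methylcyclohexa-2,5-diene-1,4-dione) | COC1=C(O)C(=O)C(C)=CC1=O
A4 | alternative 2 | (3E,7E,11E,15E,19E)-4,8,12,16,20,24-hexamethylpentacosa-3,7,11,15,19,23-hexaenoic acid | OC(=O)C/C=C(\C)CC/C=C(\C)CC/C=C(\C)CC/C=C(\C)CC/C=C(\C)CCC=C(C)C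
A5 | alternative 3 | 5-demethoxyubiquinone-6 (2-[(2E,6E,10E,14E,18E)-3,7,11,15,19,23-hexamethyltetracosa-2,6,10,14,18,22-hexaen-1-yl]-6-methoxy-3-methylcyclohexa-2,5-diene-1,4-dione) | COC1=CC(=O)C(C)=C(C/C=C(\C)CC/C=C(\C)CC/C=C(\C)CC/C=C(\C)CC/C=C(\C)CCC=C(C)C)C1=O
A6 | alternative 3 | 1-methoxy-4-methyl-3-[(2E,6E,10E,14E,18E)-3,7,11,15,19,23-hexamethyltetracosa-2,6,10,14,18,22-hexaen-1-yl]-7-oxabicyclo[4.1.0]hept-3-ene-2,5-dione (racemic) | COC12OC1C(=O)C(C)=C(C/C=C(\C)CC/C=C(\C)CC/C=C(\C)CC/C=C(\C)CC/C=C(\C)CCC=C(C)C)C2=O
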